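The spiro carbon C2 (O1' endo, C3' exo) is fixed first, by exo-face C–C bond formation on camphenilone, and stored in a spiro-β-lactone that already holds O1', C2, C3' and C4' of the pyran ring. In the key step an ortho-fluoroaryllithium opens this four-membered ring at the acyl carbon C4', and the liberated tertiary alkoxide then displaces fluoride at C8a'. The two arene carbons C4a' and C8a' are thereby inserted into the acyl–oxygen bond: the oxetanone grows by two atoms into the chromanone ring while the C2–O1' bond is never broken. The step exploits the 1,2-relationship of O1' and C4' on the arene. Isobutyl addition, dehydration, face-selective hydrogenation and diformylation follow.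

Key step: step 5

Remark: atoms of the chromane half carry primes, those of the bicycle do not; (1S,4R)-camphene is assumed to be available in high enantiomeric purity, because its two bridgehead centres are the only source of absolute configuration.

Step 1
Reactants: 1 (1S,4R)-camphene
Product: 2 (1R,4S)-3,3-dimethylbicyclo[2.2.1]heptan-2-one (camphenilone)
Conditions: O3, CH2Cl2/MeOH, −78 °C; then Me2S, −78 °C to rt
Reagents that add atoms: ozone [O-][O+]=O
Why: Ozonolysis (Criegee mechanism) with reductive work-up should cleave only the exocyclic C=CH2 bond to the non-enolisable ketone and leave both bridgehead stereocentres untouched.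

Step 2
Reactants: 2 camphenilone; 3 S-phenyl thioacetate
Product: 5 (1R,2R,4S)-3,3-dimethylspiro[bicyclo[2.2.1]heptane-2,2'-oxetan]-4'-one, via lithium aldolate 4 (not isolated)
Conditions: LDA, THF, −78 °C; then 2, −78 °C to 0 °C
Reagents that add atoms: none
Why: Thiol ester enolate aldol–lactonisation: the lithium enolate should add to the carbonyl from the exo face (anti to the endo hydrogens at C5/C6, the usual sense for 3,3-dimethylnorbornan-2-ones), which places C3' exo and the oxygen endo (2R), and the aldolate then closes 4-exo-trig on the thiol ester with loss of thiophenolate, making the hindered addition irreversible.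

Step 3
Reactants: 6 5-fluorobenzene-1,3-diol
Product: 7 1,3-bis(benzyloxy)-5-fluorobenzene
Conditions: BnBr, K2CO3, DMF, 60 °C
Reagents that add atoms: benzyl bromide BrCc1ccccc1
Why: Williamson ether synthesis on both phenols; benzyl should survive organolithium and acid and is removed later in the hydrogenation step.

Step 4
Reactants: 7 1,3-bis(benzyloxy)-5-fluorobenzene
Product: 8 1,5-bis(benzyloxy)-2-bromo-3-fluorobenzene
Conditions: NBS, MeCN, 0 °C to rt
Reagents that add atoms: N-bromosuccinimide O=C1CCC(=O)N1Br
Why: Electrophilic aromatic bromination should go para to one benzyloxy group at the less crowded position between fluorine and oxygen, not between the two benzyloxy groups, giving the bromide needed for lithiation ortho to fluorine.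

Step 5
Reactants: 8 1,5-bis(benzyloxy)-2-bromo-3-fluorobenzene; 5 spiro-β-lactone
Product: 11 (1R,2R,4S)-5',7'-bis(benzyloxy)-3,3-dimethylspiro[bicyclo[2.2.1]heptane-2,2'-chroman]-4'-one, via aryllithium 9 (not isolated), via lithium alkoxide ketone 10 (not isolated)
Conditions: n-BuLi, THF, −78 °C; then 5, −78 °C; then DMPU, −78 to 45 °C
Reagents that add atoms: none
Why: Bromine–lithium exchange gives the ortho-fluoroaryllithium 9, which attacks the strained lactone carbonyl C4' (nucleophilic acyl substitution); the tetrahedral intermediate collapses with acyl–oxygen cleavage to the lithium alkoxide of the 2-fluoroaryl ketone 10, and on warming with DMPU this alkoxide displaces fluoride at C8a' by addition–elimination (SNAr through a Meisenheimer adduct), so that C4a' and C8a' are inserted into the acyl–oxygen bond and the four-membered ring becomes the six-membered chromanone ring. The closest known reactions are the opening of β-lactones by organolithiums to β-hydroxy ketones and the base-induced cyclisation of 2-fluorophenyl β-hydroxyalkyl ketones to chroman-4-ones. The six-membered ring closes by 6-exo-trig attack of oxygen on the fluorine-bearing arene carbon, which is activated by the ortho carbonyl group just formed. No stereocentre is created: C2 keeps the configuration set in step 2 because the C2–O bond is never broken, and a retro-aldol/aldol excursion of 10 should return the same exo adduct. The step needs acyl rather than alkyl C–O attack and a single addition; the quaternary, neopentyl-type C2 excludes SN2 opening, and the 2,6-disubstituted aryl ketone released is too shielded to add a second, equally hindered aryllithium at −78 °C.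

Step 6
Reactants: 11 spiro-chromanone
Product: 13 (1R,2S,4S)-5',7'-bis(benzyloxy)-3,3-dimethyl-4'-(2-methylpropyl)spiro[bicyclo[2.2.1]heptane-2,2'-chromene], via tertiary alcohol 12 (not isolated)
Conditions: i-BuMgBr, CeCl3, THF, −78 to 0 °C; aq. NH4Cl; then TsOH·H2O (cat.), toluene, 40 °C
Reagents that add atoms: isobutylmagnesium bromide CC(C)C[Mg]Br
Why: Organocerium 1,2-addition (low basicity suppresses enolisation at C3' and the β-elimination of phenoxide that would follow) gives the tertiary benzylic alcohol, whose acid-catalysed E1 dehydration through the arene-stabilised C4' cation should give the conjugated 2H-chromene; the carbinol centre is destroyed again, so its configuration does not matter.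

Step 7
Reactants: 13 spiro-chromene
Product: 14 (1R,2R,4S,4'S)-3,3-dimethyl-4'-(2-methylpropyl)spiro[bicyclo[2.2.1]heptane-2,2'-chromane]-5',7'-diol
Conditions: H2 (4 bar), Pd/C, EtOAc/EtOH, rt
Reagents that add atoms: none
Why: Heterogeneous hydrogenation with concurrent hydrogenolysis of both benzyl ethers: H2 should add to the C3'=C4' face on the side of the bridgehead C1–H, because the exo-methyl group on C3 lies over the other face of the C2–C3' bond, so the isobutyl group ends cis to the gem-dimethyl carbon, i.e. (4'S).

Step 8
Reactants: 14 chromane-5',7'-diol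
Product: 15 (1R,2R,4S,4'S)-5',7'-dihydroxy-3,3-dimethyl-4'-(2-methylpropyl)spiro[bicyclo[2.2.1]heptane-2,2'-chromane]-6',8'-dicarbaldehyde
Conditions: POCl3, DMF, 0 °C to rt; then aq. NaOAc, 60 °C
Reagents that add atoms: N,N-dimethylformamide CN(C)C=O; water O
Why: Double Vilsmeier–Haack formylation: the only two free ring positions, C6' and C8', are each ortho and para to oxygen, and hydrolysis of the bis-iminium salt should give the dialdehyde.

Compound list
1 | (1S,4R)-2,2-dimethyl-3-methylidenebicyclo[2.2.1]heptane, (−)-camphene | C=C1[C@@H]2CC[C@@H](C2)C1(C)C | starting material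
2 | (1R,4S)-3,3-dimethylbicyclo[2.2.1]heptan-2-one, camphenilone | O=C1[C@@H]2CC[C@@H](C2)C1(C)C | intermediate
3 | S-phenyl thioacetate | CC(=O)Sc1ccccc1 | starting material
4 | lithium (1R,2R,4S)-3,3-dimethyl-2-[2-oxo-2-(phenylsulfanyl)ethyl]bicyclo[2.2.1]heptan-2-olate | [Li+].[O-][C@]1(CC(=O)Sc2ccccc2)[C@@H]2CC[C@@H](C2)C1(C)C | intermediate
5 | (1R,2R,4S)-3,3-dimethylspiro[bicyclo[2.2.1]heptane-2,2'-oxetan]-4'-one (oxygen endo, CH2 exo) | O=C1C[C@@]2(O1)[C@@H]1CC[C@@H](C1)C2(C)C | intermediate
6 | 5-fluorobenzene-1,3-diol | Oc1cc(O)cc(F)c1 | starting material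
7 | 1,3-bis(benzyloxy)-5-fluorobenzene | Fc1cc(OCc2ccccc2)cc(OCc2ccccc2)c1 | intermediate
8 | 1,5-bis(benzyloxy)-2-bromo-3-fluorobenzene | Brc1c(F)cc(OCc2ccccc2)cc1OCc1ccccc1 | intermediate
9 | [2,4-bis(benzyloxy)-6-fluorophenyl]lithium | [Li]c1c(F)cc(OCc2ccccc2)cc1OCc1ccccc1 | intermediate
10 | lithium (1R,2R,4S)-2-{2-[2,4-bis(benzyloxy)-6-fluorophenyl]-2-oxoethyl}-3,3-dimethylbicyclo[2.2.1]heptan-2-olate | [Li+].[O-][C@]1(CC(=O)c2c(F)cc(OCc3ccccc3)cc2OCc2ccccc2)[C@@H]2CC[C@@H](C2)C1(C)C | intermediate
11 | (1R,2R,4S)-5',7'-bis(benzyloxy)-3,3-dimethylspiro[bicyclo[2.2.1]heptane-2,2'-chroman]-4'-one | O=C1C[C@@]2(Oc3cc(OCc4ccccc4)cc(OCc4ccccc4)c13)[C@@H]1CC[C@@H](C1)C2(C)C | intermediate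
12 | (1R,2R,4S)-5',7'-bis(benzyloxy)-3,3-dimethyl-4'-(2-methylpropyl)spiro[bicyclo[2.2.1]heptane-2,2'-chroman]-4'-ol (C4' epimers) | CC(C)CC1(O)C[C@@]2(Oc3cc(OCc4ccccc4)cc(OCc4ccccc4)c13)[C@@H]1CC[C@@H](C1)C2(C)C | intermediate
13 | (1R,2S,4S)-5',7'-bis(benzyloxy)-3,3-dimethyl-4'-(2-methylpropyl)spiro[bicyclo[2.2.1]heptane-2,2'-chromene] (same arrangement at C2 as in 11; the descriptor changes by priority only) | CC(C)CC1=C[C@@]2(Oc3cc(OCc4ccccc4)cc(OCc4ccccc4)c13)[C@@H]1CC[C@@H](C1)C2(C)C | intermediate
14 | (1R,2R,4S,4'S)-3,3-dimethyl-4'-(2-methylpropyl)spiro[bicyclo[2.2.1]heptane-2,2'-chromane]-5',7'-diol | CC(C)C[C@H]1C[C@@]2(Oc3cc(O)cc(O)c31)[C@@H]1CC[C@@H](C1)C2(C)C | intermediate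
15 | (1R,2R,4S,4'S)-5',7'-dihydroxy-3,3-dimethyl-4'-(2-methylpropyl)spiro[bicyclo[2.2.1]heptane-2,2'-chromane]-6',8'-dicarbaldehyde | CC(C)C[C@H]1C[C@@]2(Oc3c(C=O)c(O)c(C=O)c(O)c31)[C@@H]1CC[C@@H](C1)C2(C)C | target

Total step count: 8. Longest linear sequence: 6 steps (steps 1, 2, 5, 6, 7, 8 from camphene; the arene branch, steps 3 and 4, joins at step 5).

Steps most likely to fail:

1. Step 5. Three processes may interfere: proton transfer from the C3' methylene of 10 to unreacted 9; retro-aldol fragmentation of 10 before the slow ipso-substitution by the lithium alkoxide; and, if base survives, enolisation of 11 followed by β-elimination of the phenoxide, which would open the ring and endanger the configuration at C2. The fallback sets out from 5 (with 9 made from 8 as before) and returns at 11. The lactone is opened with the chloromagnesium amide of N,O-dimethylhydroxylamine (MeNH(OMe)·HCl, i-PrMgCl, THF) to the β-hydroxy Weinreb amide F1. The tertiary alcohol is capped with TMSOTf and 2,6-lutidine to give the silyl ether F2. Aryllithium 9 is added at −78 °C (Weinreb ketone synthesis: the chelated tetrahedral intermediate releases the ketone only on work-up, and no alkoxide is present to fragment) to give the aryl ketone F3. CsF in DMF then removes silicon, and the alkoxide so formed closes to 11 by the same SNAr.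

2. Step 2. The aldol addition at the very hindered carbonyl may revert faster than the aldolate lactonises, leaving the thiol ester enolate to condense with itself. The fallback sets out from 2 and returns at 5. A Reformatsky reaction (activated Zn, ethyl bromoacetate, THF, reflux) should give the hydroxy ester F4 with the same exo-face selectivity. Saponification with LiOH gives the hydroxy acid F5, and activation of the carboxyl group with benzenesulfonyl chloride in pyridine at 0 °C closes the β-lactone 5.

3. Step 7. Hydrogen may be delivered to the wrong face or to both faces of the hindered trisubstituted alkene, and the allylic C2–O bond may be hydrogenolysed before the alkene is saturated. The fallback sets out from 11 and returns at 14; it inverts the order of bond formation at C4', so that the accessible face receives carbon instead of hydrogen. NaBH4 reduces 11 to the chroman-4'-ol F6 (either epimer serves). BF3·OEt2 at −78 °C ionises it to the benzylic cation, which methallyltrimethylsilane attacks on the open face (Hosomi–Sakurai-type substitution) to give the 4'-(2-methylallyl)chromane F7. H2 over Pd/C then saturates the side-chain alkene and removes both benzyl groups to give 14.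

Further compounds
F1 | step 5 | 2-[(1R,2R,4S)-2-hydroxy-3,3-dimethylbicyclo[2.2.1]heptan-2-yl]-N-methoxy-N-methylacetamide | CON(C)C(=O)C[C@@]1(O)[C@@H]2CC[C@@H](C2)C1(C)C
F2 | step 5 | 2-[(1R,2R,4S)-3,3-dimethyl-2-(trimethylsilyloxy)bicyclo[2.2.1]heptan-2-yl]-N-methoxy-N-methylacetamide | CON(C)C(=O)C[C@@]1(O[Si](C)(C)C)[C@@H]2CC[C@@H](C2)C1(C)C
F3 | step 5 | 1-[2,4-bis(benzyloxy)-6-fluorophenyl]-2-[(1R,2R,4S)-3,3-dimethyl-2-(trimethylsilyloxy)bicyclo[2.2.1]heptan-2-yl]ethan-1-one | C[Si](C)(C)O[C@]1(CC(=O)c2c(F)cc(OCc3ccccc3)cc2OCc2ccccc2)[C@@H]2CC[C@@H](C2)C1(C)C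
F4 | step 2 | ethyl 2-[(1R,2R,4S)-2-hydroxy-3,3-dimethylbicyclo[2.2.1]heptan-2-yl]acetate | CCOC(=O)C[C@@]1(O)[C@@H]2CC[C@@H](C2)C1(C)C
F5 | step 2 | 2-[(1R,2R,4S)-2-hydroxy-3,3-dimethylbicyclo[2.2.1]heptan-2-yl]acetic acid | OC(=O)C[C@@]1(O)[C@@H]2CC[C@@H](C2)C1(C)C
F6 | step 7 | (1R,2R,4S)-5',7'-bis(benzyloxy)-3,3-dimethylspiro[bicyclo[2.2.1]heptane-2,2'-chroman]-4'-ol (C4' epimers) | OC1C[C@@]2(Oc3cc(OCc4ccccc4)cc(OCc4ccccc4)c13)[C@@H]1CC[C@@H](C1)C2(C)C
F7 | step 7 | (1R,2R,4S,4'S)-5',7'-bis(benzyloxy)-3,3-dimethyl-4'-(2-methylprop-2-en-1-yl)spiro[bicyclo[2.2.1]heptane-2,2'-chromane] | CC(=C)C[C@H]1C[C@@]2(Oc3cc(OCc4ccccc4)cc(OCc4ccccc4)c31)[C@@H]1CC[C@@H](C1)C2(C)C
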